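Ring numbering used throughout: C1 carries the tigloyloxymethyl carbon C7, C2 is the ketone, C3 the free carbinol, C4 the isopropyl carbon, C5 the ring tigloyloxy carbon, C6 the vinylic CH.
Retrosynthesis cuts, in this order: the C3–O bond (α′-hydroxylation), the C7–O ester, the C1–C7 bond (Morita–Baylis–Hillman with formaldehyde), the C2 oxygen (allylic C–H oxidation), the C5–O ester, and last the C5–H bond, leading back to racemic 6-isopropylcyclohex-2-enone and, by Birch chemistry, to 2-isopropylphenol.
Forward, the only carbocycle is the benzene ring of the phenol, dearomatised and never re-formed; the appendages then go on in the order C5 tiglate, C2 oxygen, C7, C7 tiglate, C3 hydroxyl.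
Enabling feature: in the six-membered ring the isopropyl carbon C4 is the direct neighbour of the oxygen-bearing C5 and the two substituents are cis, so with C5 as a ketone C4–H is an enolisable α-hydrogen and a racemic enone can be funnelled through its dienolate into one cis allylic alcohol by carbonyl-selective asymmetric hydrogenation.
Stereochemistry: C4 and C5 (absolute and cis) come from the chiral Ru catalyst in that dynamic kinetic hydrogenation; C3 comes from substrate control (oxidant anti to the cis isopropyl/tigloyloxy pair); both E-alkenes are carried in from tiglic acid.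

Key step: step 4

Assumption: the sense of induction of the Ru diphosphine/diamine catalyst is carried over from the saturated 2-isopropylcyclohexanone case, which points to the (R)-BINAP/(S,S)-DPEN pairing for the (1S,6S) alcohol; if the opposite sense were found, the mirror-image catalyst would be used with no other change.
Notation: tigloyl/tiglate = (E)-2-methylbut-2-enoyl/-enoate. The descriptor at the ring tigloyloxy carbon changes from S (6, 9, 11) to R (13–15) and back to S (16, 17) through CIP priorities only; no centre is inverted.

Step 1
Reactants: 1 2-isopropylphenol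
Product: 2 2-isopropylanisole
Conditions: MeI, K2CO3, acetone, reflux
Reagents that add atoms: iodomethane, CI
Why: Williamson ether synthesis, in which the phenoxide formed by carbonate is methylated on oxygen by SN2 attack on iodomethane and the arene offers no other nucleophilic site.

Step 2
Reactants: 2 2-isopropylanisole
Product: 3 1-methoxy-2-isopropylcyclohexa-1,4-diene
Conditions: Li, NH3(l), THF, t-BuOH, −78 → −33 °C; NH4Cl quench
Reagents that add atoms: none
Why: Birch reduction, in which the radical anion and the derived cyclohexadienyl anion are protonated at the two unsubstituted, mutually para positions (C3 and C6 of the anisole), so both donor substituents stay on one double bond and the unconjugated 1,4-diene results.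

Step 3
Reactants: 3 1-methoxy-2-isopropylcyclohexa-1,4-diene
Product: 5 rac-6-isopropylcyclohex-2-en-1-one, via 6-isopropylcyclohex-3-en-1-one 4 (not isolated)
Conditions: 2 M aq. HCl, THF, rt → 45 °C
Reagents that add atoms: water, O
Why: Acid-catalysed enol ether hydrolysis, in which protonation at the isopropyl-bearing carbon, hydration and loss of methanol give the β,γ-enone 4, which the same acid moves into conjugation through its dienol; the new C4 centre is deliberately left racemic because step 4 is stereoconvergent.

Step 4
Reactants: 5 rac-6-isopropylcyclohex-2-en-1-one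
Product: 6 (1S,6S)-6-isopropylcyclohex-2-en-1-ol
Conditions: trans-RuCl2[(R)-binap][(S,S)-dpen] (0.2 mol%), t-BuOK (2 mol%), H2 (8 atm), i-PrOH, 25 °C
Reagents that add atoms: none
Why: Proposed new method: tert-butoxide turns the precatalyst into the Ru hydride/amine N–H species, which passes hydride and proton to the C5=O group through an outer-sphere six-membered transition state without binding the C6=C1 alkene, while the same base reversibly forms the cross-conjugated C4=C5 dienolate of 5, which can be reprotonated only at C4, so the two enantiomers interconvert and the alkene stays in place. The closest known reaction types are the base-mediated dynamic kinetic asymmetric hydrogenation of racemic 2-isopropylcyclohexanone to the cis alcohol and the carbonyl-selective hydrogenation of cyclic enones, both with this catalyst family (Noyori-type asymmetric hydrogenation). The step forms no ring. C5 is set by the chiral catalyst, which delivers hydride along the equatorial trajectory to the enantiomer that has its isopropyl group equatorial and so gives the axial hydroxyl cis to isopropyl; C4 is set by the same catalyst through its choice of one enantiomer of the racemising ketone, and is locked once the carbonyl is gone. The step needs C=O over C=C chemoselectivity, cis diastereoselectivity and racemisation faster than reduction of the mismatched enantiomer: the bifunctional mechanism secures the first, and the bulky isopropyl group directly beside the carbonyl together with the acidic C4–H secure the other two.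

Step 5
Reactants: 7 tiglic acid
Product: 8 tigloyl chloride
Conditions: (COCl)2, DMF (cat.), CH2Cl2, 0 °C → rt; volatiles removed, used crude
Reagents that add atoms: oxalyl chloride, O=C(Cl)C(=O)Cl
Why: Acid chloride formation through the Vilsmeier-type chloroiminium catalyst from DMF and oxalyl chloride, run without base so that the E-alkene can neither isomerise nor deconjugate.

Step 6
Reactants: 6 (1S,6S)-6-isopropylcyclohex-2-en-1-ol; 8 tigloyl chloride
Product: 9 (1S,6S)-6-isopropylcyclohex-2-en-1-yl tiglate
Conditions: pyridine, DMAP (10 mol%), CH2Cl2, 0 °C → rt
Reagents that add atoms: none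
Why: Nucleophilic-catalysed acylation (DMAP, via the N-acylpyridinium ion) of the hindered axial alcohol, in which the C5–O bond of the alcohol is not broken, so C5 keeps its configuration, and pyridine is too weak a base to deconjugate the tigloyl group through a vinylketene.

Step 7
Reactants: 9 (1S,6S)-6-isopropylcyclohex-2-en-1-yl tiglate
Product: 11 (4S,5S)-5-isopropyl-4-(tigloyloxy)cyclohex-2-en-1-one, via allylic tert-butyl peroxide 10 (not isolated)
Conditions: Rh2(cap)4 (1 mol%), t-BuOOH (5 equiv, in decane), K2CO3 (cat.), CH2Cl2, rt
Reagents that add atoms: tert-butyl hydroperoxide, CC(C)(C)OO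
Why: Dirhodium-catalysed allylic oxidation with TBHP, in which a tert-butylperoxyl radical abstracts hydrogen from C2, the only ring allylic methylene (C5–H is deactivated by its acyloxy group and the tigloyl alkene is electron-poor), the allyl radical is capped at C2, the terminus remote from the ester, and the mixed peroxide 10 loses tert-butanol (Kornblum–DeLaMare fragmentation) to give the enone without touching C4 or C5.

Step 8
Reactants: 11 (4S,5S)-5-isopropyl-4-(tigloyloxy)cyclohex-2-en-1-one; 12 formaldehyde (37% aqueous)
Product: 13 (4R,5S)-2-(hydroxymethyl)-5-isopropyl-4-(tigloyloxy)cyclohex-2-en-1-one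
Conditions: DMAP (0.3 equiv), THF/H2O, rt
Reagents that add atoms: none
Why: Morita–Baylis–Hillman reaction, in which DMAP adds to C6, the C1 enolate undergoes aldol addition to formaldehyde and loss of DMAP restores the enone, a sequence precedented for 4-oxygenated cyclohex-2-enones that creates no stereocentre and uses a base too weak to remove the γ-hydrogen at C5.

Step 9
Reactants: 13 (4R,5S)-2-(hydroxymethyl)-5-isopropyl-4-(tigloyloxy)cyclohex-2-en-1-one; 8 tigloyl chloride
Product: 14 (4R,5S)-5-isopropyl-4-(tigloyloxy)-2-[(tigloyloxy)methyl]cyclohex-2-en-1-one
Conditions: pyridine, CH2Cl2, 0 °C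
Reagents that add atoms: none
Why: Acylation of the unhindered primary allylic alcohol by the acid chloride with pyridine as base, DMAP being left out to avoid SN2′ attack on the allylic ester that is being formed.

Step 10
Reactants: 14 (4R,5S)-5-isopropyl-4-(tigloyloxy)-2-[(tigloyloxy)methyl]cyclohex-2-en-1-one
Product: 15 [(3R,4R)-4-isopropyl-3-(tigloyloxy)-6-(triethylsilyloxy)cyclohexa-1,5-dien-1-yl]methyl tiglate
Conditions: TESOTf, Et3N, CH2Cl2, −78 → −20 °C; cold NaHCO3 work-up, used at once
Reagents that add atoms: triethylsilyl trifluoromethanesulfonate, CC[Si](CC)(CC)OS(=O)(=O)C(F)(F)F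
Why: Soft enolisation (silyl triflate/tertiary amine), in which O-silylation of the ketone makes the α′ hydrogens at C3 the kinetically accessible acidic site and gives the cross-conjugated 2-silyloxy-1,3-diene, as is usual for cyclohex-2-enones, with no strong base to attack the esters and no change at C4 or C5.

Step 11
Reactants: 15 [(3R,4R)-4-isopropyl-3-(tigloyloxy)-6-(triethylsilyloxy)cyclohexa-1,5-dien-1-yl]methyl tiglate
Product: 17 (4S,5R,6R)-6-hydroxy-5-isopropyl-4-(tigloyloxy)-2-[(tigloyloxy)methyl]cyclohex-2-en-1-one (the target CNP0326914.1), via silyloxy epoxide 16 (not isolated)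
Conditions: DMDO (acetone), CH2Cl2, −78 → −30 °C; then HF·pyridine, THF, 0 °C
Reagents that add atoms: dimethyldioxirane, CC1(C)OO1
Why: Rubottom oxidation, in which neutral DMDO epoxidises the electron-rich C2=C3 enol silane, not the ester-substituted alkenes, on the ring face opposite the cis isopropyl (C4) and tigloyloxy (C5) groups, and HF·pyridine then removes silicon with opening of the silyloxy epoxide to the α-hydroxy ketone, so the C3 hydroxyl should end trans to isopropyl (6R in the systematic name).

Compound list
1 | 2-isopropylphenol | CC(C)c1ccccc1O | starting material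
2 | 2-isopropylanisole | COc1ccccc1C(C)C | intermediate
3 | 1-methoxy-2-isopropylcyclohexa-1,4-diene | COC1=C(C(C)C)CC=CC1 | intermediate
4 | 6-isopropylcyclohex-3-en-1-one (racemic, not isolated) | CC(C)C1CC=CCC1=O | intermediate
5 | rac-6-isopropylcyclohex-2-en-1-one | CC(C)C1CCC=CC1=O | intermediate
6 | (1S,6S)-6-isopropylcyclohex-2-en-1-ol (cis) | C1=C[C@H](O)[C@H](C(C)C)CC1 | intermediate
7 | tiglic acid, (E)-2-methylbut-2-enoic acid | C/C=C(\C)C(=O)O | starting material
8 | tigloyl chloride, (E)-2-methylbut-2-enoyl chloride | C/C=C(\C)C(=O)Cl | intermediate
9 | (1S,6S)-6-isopropylcyclohex-2-en-1-yl tiglate | C1=C[C@H](OC(=O)/C(C)=C/C)[C@H](C(C)C)CC1 | intermediate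
10 | (1S,6S)-4-(tert-butylperoxy)-6-isopropylcyclohex-2-en-1-yl tiglate (C4 epimers, not isolated) | CC(C)(C)OOC1C=C[C@H](OC(=O)/C(C)=C/C)[C@H](C(C)C)C1 | intermediate
11 | (4S,5S)-5-isopropyl-4-(tigloyloxy)cyclohex-2-en-1-one | O=C1C=C[C@H](OC(=O)/C(C)=C/C)[C@H](C(C)C)C1 | intermediate
12 | formaldehyde | C=O | starting material
13 | (4R,5S)-2-(hydroxymethyl)-5-isopropyl-4-(tigloyloxy)cyclohex-2-en-1-one | OCC1=C[C@H](OC(=O)/C(C)=C/C)[C@H](C(C)C)CC1=O | intermediate
14 | (4R,5S)-5-isopropyl-4-(tigloyloxy)-2-[(tigloyloxy)methyl]cyclohex-2-en-1-one | C/C=C(\C)C(=O)OCC1=C[C@H](OC(=O)/C(C)=C/C)[C@H](C(C)C)CC1=O | intermediate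
15 | [(3R,4R)-4-isopropyl-3-(tigloyloxy)-6-(triethylsilyloxy)cyclohexa-1,5-dien-1-yl]methyl tiglate | C/C=C(\C)C(=O)OCC1=C[C@H](OC(=O)/C(C)=C/C)[C@H](C(C)C)C=C1O[Si](CC)(CC)CC | intermediate
16 | [(1R,4S,5S,6R)-5-isopropyl-4-(tigloyloxy)-1-(triethylsilyloxy)-7-oxabicyclo[4.1.0]hept-2-en-2-yl]methyl tiglate (epoxide oxygen anti to isopropyl, not isolated) | C/C=C(\C)C(=O)OCC1=C[C@H](OC(=O)/C(C)=C/C)[C@H](C(C)C)[C@H]2O[C@@]12O[Si](CC)(CC)CC | intermediate
17 | (4S,5R,6R)-6-hydroxy-5-isopropyl-4-(tigloyloxy)-2-[(tigloyloxy)methyl]cyclohex-2-en-1-one (CNP0326914.1) | C/C=C(\C)C(=O)OCC1=C[C@H](OC(=O)/C(C)=C/C)[C@H](C(C)C)[C@@H](O)C1=O | target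

Total step count: 11. Longest linear sequence: 10 steps (steps 1–4 and 6–11, from 2-isopropylphenol to the target; step 5 is a one-step side branch).

Steps most likely to fail

1. Step 4 (the proposed new method). Racemisation of the enone through its dienolate may be slower than hydrogenation of the mismatched enantiomer, which would erode both the enantiomeric purity and the cis selectivity. The alkoxide may also trigger conjugate addition or oligomerisation of the β-unsubstituted enone before it is reduced. The fallback replaces dynamic hydrogenation by a classical resolution built from known reactions. It sets out from 5, which is reduced 1,2 with DIBAL-H (toluene, −78 °C). The cis racemate, rac-cis-6-isopropylcyclohex-2-en-1-ol F1, is separated from any trans isomer and resolved by lipase-catalysed acylation (Burkholderia cepacia lipase, vinyl acetate, MTBE, rt). By the empirical size rule for lipase acylation of secondary alcohols, the (1R) enantiomer should be acetylated to (1R,6R)-6-isopropylcyclohex-2-en-1-yl acetate F2. The alcohol left unreacted should be the (1S,6S) enantiomer, which is compound 6, and the route is rejoined there at step 6, with at most half of the material carried on.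

2. Step 8. Conjugate addition of the amine at C6, which is flanked by the C5 ester, may be slow, so that the aldol with formaldehyde stalls and dimerisation of the enone or ester hydrolysis takes over. The fallback forms the C1–C7 bond by cross-coupling instead of organocatalytic aldol. It sets out from 11: α-iodination (I2, pyridine, CH2Cl2, 0 °C → rt) should give (4R,5S)-2-iodo-5-isopropyl-4-(tigloyloxy)cyclohex-2-en-1-one F3. Stille coupling of this iodide with (tributylstannyl)methanol (Pd(PPh3)4, dioxane, 80 °C) then installs C7 as the free hydroxymethyl group and returns to the route at 13.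

3. Step 11. Facial selectivity in the epoxidation of the enol silane may be poor, regiocontrol may already be lost one step earlier (γ-deprotonation at C5 instead of α′ at C3), or the labile silyloxy epoxide may undergo silyl transfer or elimination. The fallback is a direct enolate oxidation with reagent control and sets out from 14. LiHMDS (THF, −78 °C) forms the kinetic α′ enolate, the lithium C2=C3 enolate of 14 F4. This is hydroxylated in the same flask with a (camphorsulfonyl)oxaziridine (Davis oxidation), the reagent antipode being chosen to reinforce attack anti to the isopropyl group. Quenching with aqueous NH4Cl should give 17 directly, so the fallback replaces both steps 10 and 11.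

Further compounds
F1 | step 4 | rac-cis-6-isopropylcyclohex-2-en-1-ol (both enantiomers) | C1=C[C@H](O)[C@H](C(C)C)CC1.C1=C[C@@H](O)[C@@H](C(C)C)CC1
F2 | step 4 | (1R,6R)-6-isopropylcyclohex-2-en-1-yl acetate | C1=C[C@@H](OC(C)=O)[C@@H](C(C)C)CC1
F3 | step 8 | (4R,5S)-2-iodo-5-isopropyl-4-(tigloyloxy)cyclohex-2-en-1-one | IC1=C[C@H](OC(=O)/C(C)=C/C)[C@H](C(C)C)CC1=O
F4 | step 11 | lithium C2=C3 enolate of 14 | C/C=C(\C)C(=O)OCC1=C[C@H](OC(=O)/C(C)=C/C)[C@H](C(C)C)C=C1O[Li]
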